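## The problem

Target 21 is a 2,6,6-trimethylcyclohex-2-ene with an isovalerate on one ring carbon and a 7-coumarinyl ether on an exocyclic methylene; the labels used throughout are C1 (methyl-bearing alkene carbon), C2 (alkene CH), C3 (ring CH2), C4 (acyloxy carbon), C5 (gem-dimethyl carbon), C6 (ring CH) and C8 (the oxymethylene carbon on C6). The two stereocentres, C4 (R) and C6 (S), flank quaternary C5 and are cis, and since the open 1,3-relationship gives no dependable bias, C4 can steer C6 only while its oxygen is tied to C8 in a bridge. The C1=C2 alkene must stay β,γ to C8, although base can move it into conjugation or into the exocyclic position whenever C8 is at the carbonyl level. The coumarin lactone and the isovalerate do not survive hydride, alkoxide or strong nucleophiles, so both must enter late. The cis C4–OH/C8–OH pair closes readily to a bridged ether once the primary position is activated, so the two oxygens must be differentiated before the aryl ether is made. The enabling feature is C6 itself, a methine bonded to C1, to quaternary C5 and to exocyclic C8: putting C8 back into the ring between C1 and C6 reveals a 2,6,6-trimethylcyclohept-2-enone. That seven-membered ring already holds all ten carbons, the methyl group and the alkene, and the future C6 is its only enolisable α′ position.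

## Retrosynthesis

**Aryl ether.** The O–C8 bond of 21 is cut last, giving hydroxy ester 19 and umbelliferone 20. Cutting the ester last instead would leave a free cis secondary hydroxyl while C8 is activated and invite bridged-ether formation. The forward step is a Mitsunobu etherification at a β-branched primary alcohol under neutral conditions that spare both esters.

**Isovalerate.** The ester C–O bond at C4 is cut to diol 15 and isovaleryl chloride 16. Because the primary hydroxyl is the more reactive one, it is masked in the same flask (silyl ether 17, then ester 18) and released afterwards. The forward steps must tell a primary from a neopentylic secondary alcohol, which is easy.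

**Diol to lactone.** Both C–O functions of 15 are traced to bridged lactone 14. The lactone holds the cis relationship in a ring and reduces the problem to one carbonyl group. The forward reaction is a hydride reduction.

**Lactone as stereochemical lock.** The lactone C–O bond is cut to hydroxy ester 13, and this to silyl ether 12. This cut is preferred over relying on a perfectly face-selective protonation at C6. Only a cis hydroxy ester can lactonise, the closure runs under base that equilibrates C6, and the bridgehead of 14 cannot enolise, so the configuration is corrected and then fixed.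

**Ring bond C1–C6 (key).** Ester 12 is traced to α′-diazo enone 9 by breaking C1–C6 and returning C8 to the ring as a carbonyl carbon. The neighbouring option was an enolate alkylation at C6, but that would have to create the hindered methine with no stereochemical help. Precursor 9 has one stereocentre fewer. The forward reaction is a Wolff ring contraction with alkenyl migration.

**Diazo group and protection.** Diazo ketone 9 comes from silyl enone 7 by way of activated diketone 8, and 7 from hydroxy enone 6. Quaternary C6 of the cycloheptenone leaves C7 as the single α′ site, so no regiochemical question arises.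

**The oxygen stereocentre.** The C5–O bond and the C4–H bond of 6 are traced to epoxide 5 and then to achiral eucarvone 4. A catalyst-controlled epoxidation of the cis γ,δ-alkene sets the only stereocentre that must be set absolutely. Reductive removal of the allylic C–O bond then leaves the alcohol.

**Seven-membered ring.** Eucarvone 4 is taken back through carenone 3 and hydrobromide 2 to (R)-carvone 1. This is a two-step ring expansion from a bulk terpene; the stereocentre of 1 is erased on the way.

## Roads not taken

Alternative 1: The cut is the C6–C8 bond, with C8 delivered as a formaldehyde unit from the C4 oxygen.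
- Forward: SnCl4 or In(OTf)3 would ionise methoxymethyl ether A1 to an oxocarbenium ion. Its carbon attacks C6 of the ring alkene, the tertiary C1 cation loses a proton from C2, and bridged ether A2 results. Acylative ether cleavage with 16 would give chloromethyl ester A3, to be displaced by 20.
- Merits: C4 dictates C6 because only a cis bridge can form. One step makes the C–C bond and the stereocentre, and the six-membered ring is never built. The step count is roughly half that of the chosen plan, which is a real advantage.
- Weak points: the C1 cation can lose a proton from the methyl group as readily as from C2, or be captured by halide, so the alkene position rests on a slight preference. Attack at C6 occurs beside the quaternary carbon and needs the axial conformer. The acylative opening must cleave O–C8 and not O–C4 under conditions that can ionise a homoallylic system. A3 is a β-branched primary chloride next to a quaternary carbon, a poor partner for a phenoxide.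
- Comparison: against the shorter count, the chosen plan offers an alkene that is present from 4 onward and never generated by elimination, and an ether bond made from an alcohol under Mitsunobu conditions.

Alternative 2: The cut is the C3–C4 bond; the cyclohexene arises from a cyclobutane.
- Forward: the potassium alkoxide of vinylcyclobutanol A4 (KH, 18-crown-6) would undergo an oxyanion-accelerated 1,3-shift. The C4–C1 bond breaks, C4 bonds to the vinyl terminus C3, and cyclohexenol A5 forms.
- Merits: the shift fixes the alkene position and runs at low temperature. A5 arrives with the primary oxygen silylated and the secondary one free, so the end-game is acylation, desilylation and etherification. In this respect it is better than the chosen plan, which spends steps 11 and 12 on differentiating the two oxygens.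
- Weak points: A4 carries three contiguous stereocentres on a four-membered ring, one of them a methyl/vinyl quaternary carbon next to the gem-dimethyl carbon, and no short enantioselective entry is evident. The shift probably proceeds by fragmentation and re-closure, not in concert, so the C4 configuration is decided on re-closure and may not be transferred. The ring-opened anion can also simply be protonated.
- Comparison: the chosen plan offers a precursor reached from carvone in six steps with one catalyst-set stereocentre, and a second stereocentre that is corrected thermodynamically.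

Alternative 3: The cut is the C4–O bond; C8 is the carbonyl of a bridged cyclobutanone.
- Forward: verbenone A6 would be photo-isomerised to chrysanthenone A7. Alkaline H2O2 or a peracid would add to the carbonyl, bridgehead C4 migrates to oxygen with retention, and lactone A8 results, which is the same compound as 14.
- Merits: the terpene supplies every carbon and both stereocentres, the cis relationship is built into the bicycle, and two steps would reach what the chosen plan reaches in nine. If the migration were selective this road would be preferred.
- Weak points: both carbons flanking the carbonyl are bridgehead methines. The one that must migrate (C4, next to a CH2) is electronically less apt than the allylic bridgehead C6, whose migration gives regioisomeric lactone A9, and nothing in the substrate overrides this. Peracids also threaten the alkene. The photochemical formation of A7 can proceed through α-cleavage and re-closure in either sense, which erodes optical purity.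
- Comparison: the chosen plan offers connectivity that is not in doubt (one α′ site for the diazo group, one group that can migrate) and an enantiopurity fixed in a catalytic step whose product can be assayed before the key step.

Key step: step 7

Assumption: the SMILES is read as the cis-(1R,5S) isomer (C4 R, C6 S in the labels above); the configuration of carvone 1 is irrelevant because eucarvone 4 is achiral.

## Route

Step 1
Reactants: 1 (R)-carvone
Product: 2 (5R)-5-(2-bromopropan-2-yl)-2-methylcyclohex-2-en-1-one (carvone hydrobromide)
Conditions: HBr (33% in AcOH), 0–10 °C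
Reagents that add atoms: hydrogen bromide, Br
Why: Markovnikov hydrobromination of the electron-rich 1,1-disubstituted isopropenyl alkene; the conjugated ring alkene is electron-poor and should not react.

Step 2
Reactants: 2 (5R)-5-(2-bromopropan-2-yl)-2-methylcyclohex-2-en-1-one
Product: 4 2,6,6-trimethylcyclohepta-2,4-dien-1-one (eucarvone), via car-3-en-2-one 3 (not isolated)
Conditions: KOH, MeOH, 0 °C then reflux
Reagents that add atoms: none
Why: The α′-enolate displaces the tertiary bromide (3-exo-tet) to give cyclopropyl ketone 3; γ-deprotonation then gives a norcaradiene-type dienolate that opens by 6π electrocyclic ring opening and is reprotonated to the ring-expanded dienone, which is achiral.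

Step 3
Reactants: 4 2,6,6-trimethylcyclohepta-2,4-dien-1-one
Product: 5 (4R,5S)-4,5-epoxy-2,6,6-trimethylcyclohept-2-en-1-one
Conditions: (R,R)-(salen)MnCl (5 mol %; salen = N,N′-bis(3,5-di-tert-butylsalicylidene)cyclohexane-1,2-diamine dianion), N-methylmorpholine N-oxide, mCPBA, CH2Cl2, −78 °C
Reagents that add atoms: mCPBA, O=C(OO)c1cccc(Cl)c1
Why: Jacobsen–Katsuki epoxidation; the electrophilic oxo-manganese species should choose the cis-disubstituted, more electron-rich γ,δ-alkene over the trisubstituted enone alkene, and the ring allows only the cis epoxide. Both stereocentres are set by the catalyst; by analogy with 2,2-dimethylchromenes and cis-β-methylstyrene the (R,R) complex of trivalent manganese is expected to give the (4R,5S) sense, and the antipodal catalyst is available should the sense prove opposite.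

Step 4
Reactants: 5 (4R,5S)-4,5-epoxy-2,6,6-trimethylcyclohept-2-en-1-one
Product: 6 (5R)-5-hydroxy-2,6,6-trimethylcyclohept-2-en-1-one
Conditions: Pd2(dba)3·CHCl3 (2.5 mol %), n-Bu3P, HCO2H, Et3N, 1,4-dioxane, rt
Reagents that add atoms: none
Why: Palladium-catalysed formate hydrogenolysis of an alkenyl oxirane: zerovalent palladium opens the allylic C4–O bond, formate loses CO2, and hydride is delivered to C4 so that the enone stays conjugated. The C5–O bond is not touched, so C5 keeps its configuration.

Step 5
Reactants: 6 (5R)-5-hydroxy-2,6,6-trimethylcyclohept-2-en-1-one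
Product: 7 (5R)-5-[(tert-butyldimethylsilyl)oxy]-2,6,6-trimethylcyclohept-2-en-1-one
Conditions: TBSOTf, 2,6-lutidine, CH2Cl2, −78 to 0 °C
Reagents that add atoms: tert-butyldimethylsilyl triflate, CC(C)(C)[Si](C)(C)OS(=O)(=O)C(F)(F)F
Why: Silylation with the silyl triflate, chosen because the alcohol is neopentylic; the ether shields the hydroxyl from the strong base and acylating agent of step 6 and from ketene or carbene chemistry in step 7.

Step 6
Reactants: 7 (5R)-5-[(tert-butyldimethylsilyl)oxy]-2,6,6-trimethylcyclohept-2-en-1-one
Product: 9 (5R)-5-[(tert-butyldimethylsilyl)oxy]-7-diazo-2,6,6-trimethylcyclohept-2-en-1-one, via 7-trifluoroacetyl ketone 8 (not isolated)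
Conditions: LiN(SiMe3)2, THF, −78 °C; CF3CO2CH2CF3, −78 °C; then MsN3, Et3N, H2O (1 equiv), MeCN, rt
Reagents that add atoms: methanesulfonyl azide, CS(=O)(=O)N=[N+]=[N-]; 2,2,2-trifluoroethyl trifluoroacetate, O=C(OCC(F)(F)F)C(F)(F)F (its atoms appear in intermediate 8 only)
Why: Detrifluoroacetylative (Regitz-type deacylative) diazo transfer: the kinetic α′-enolate, which can form only at C7 because C6 is quaternary, is trifluoroacetylated, and the activated 1,3-dicarbonyl 8 takes up the diazo group from the sulfonyl azide with loss of the trifluoroacetyl group. These are the usual conditions for base-sensitive α′-diazo enones.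

Step 7
Reactants: 9 (5R)-5-[(tert-butyldimethylsilyl)oxy]-7-diazo-2,6,6-trimethylcyclohept-2-en-1-one
Product: 12 methyl (1S,5R)-5-[(tert-butyldimethylsilyl)oxy]-2,6,6-trimethylcyclohex-2-ene-1-carboxylate, via silyloxy vinylketene 10 (not isolated), via ester dienol 11 (not isolated)
Conditions: hν (medium-pressure Hg lamp, Pyrex filter, λ > 300 nm), degassed MeOH, rt
Reagents that add atoms: methanol, CO
Why: Photolysis of the s-Z-locked cyclic α′-diazo enone expels N2 while the alkenyl carbon C2 shifts from the carbonyl carbon C1 to the diazo carbon C7 (Wolff rearrangement), which makes the ring bond that is C1–C6 of the target and pushes the former carbonyl carbon out of the ring as the ketene carbon of 10. Methanol adds to the ketene to give dienol 11, and kinetic α-protonation of 11 delivers the β,γ-unsaturated methyl ester with the alkene where the target needs it. The closest known reaction type is the photochemical Wolff ring contraction of cyclic 2-diazo ketones, together with the known alkenyl migration of α′-diazo enones to vinylketenes. The six-membered ring is not closed by a cyclisation; it arises from the seven-membered ring by a 1,2-shift. The new stereocentre C1 is set under substrate control when 11 is protonated at the ring carbon: with the silyloxy group pseudoequatorial, the pseudoaxial methyl of the gem-dimethyl carbon covers one face, so the proton should arrive on the other and leave the ester cis to the silyloxy group, as in 12. Complete face selectivity is not required, because C1 is re-equilibrated under base and then locked by lactonisation in step 9. The step needs migration to outrun carbene chemistry (O–H insertion, methyl shift from the neighbouring quaternary carbon), and the fixed s-Z geometry of the ring diazo ketone, which favours the concerted pathway, secures this. Only one group can migrate, so regiochemistry is not in question, and C5 is remote from the reacting atoms and keeps its configuration.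

Step 8
Reactants: 12 methyl (1S,5R)-5-[(tert-butyldimethylsilyl)oxy]-2,6,6-trimethylcyclohex-2-ene-1-carboxylate
Product: 13 methyl (1S,5R)-5-hydroxy-2,6,6-trimethylcyclohex-2-ene-1-carboxylate
Conditions: n-Bu4NF, THF, rt; aqueous work-up
Reagents that add atoms: none
Why: Fluoride-mediated desilylation frees the hydroxyl needed for lactonisation and touches no stereocentre. If the alkoxide formed on desilylation already attacks the cis ester, the result is simply lactone 14 formed early.

Step 9
Reactants: 13 methyl (1S,5R)-5-hydroxy-2,6,6-trimethylcyclohex-2-ene-1-carboxylate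
Product: 14 (1S,5R)-2,8,8-trimethyl-6-oxabicyclo[3.2.1]oct-2-en-7-one
Conditions: t-BuOK (0.3 equiv), THF–toluene, 5 Å molecular sieves, 60 °C; then AcOH
Reagents that add atoms: none
Why: Alkoxide-mediated intramolecular transesterification, driven by uptake of the released methanol on the sieves. The same base equilibrates C1 through the ester dienolate and only the cis alkoxide can reach the ester carbonyl, so any material of the opposite C1 configuration left by imperfect face selectivity in step 7 is drained into the same lactone. The bridgehead C–H of 14 cannot be enolised, which locks the configuration and the alkene position.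

Step 10
Reactants: 14 (1S,5R)-2,8,8-trimethyl-6-oxabicyclo[3.2.1]oct-2-en-7-one
Product: 15 (1R,5S)-5-(hydroxymethyl)-4,6,6-trimethylcyclohex-3-en-1-ol
Conditions: LiAlH4, THF, 0 °C to rt; aqueous NaOH work-up
Reagents that add atoms: none
Why: Hydride reduction of the lactone to the cis diol; no stereocentre is touched and the isolated trisubstituted alkene is inert.

Step 11
Reactants: 15 (1R,5S)-5-(hydroxymethyl)-4,6,6-trimethylcyclohex-3-en-1-ol; 16 3-methylbutanoyl chloride (isovaleryl chloride)
Product: 18 (1R,5S)-5-{[(tert-butyldimethylsilyl)oxy]methyl}-4,6,6-trimethylcyclohex-3-en-1-yl 3-methylbutanoate, via primary silyl ether 17 (not isolated)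
Conditions: TBSCl (1.05 equiv), Et3N, DMAP (cat.), CH2Cl2, 0 °C; then 16, Et3N, DMAP, 0 °C to rt
Reagents that add atoms: tert-butyldimethylsilyl chloride, CC(C)(C)[Si](C)(C)Cl
Why: Primary-selective silylation (the secondary hydroxyl is neopentylic and inert to the silyl chloride), followed in the same flask by DMAP-catalysed acylation of the remaining hindered alcohol. Masking the primary oxygen first keeps the cis diol from ever being activated at C8 with a free C4 hydroxyl.

Step 12
Reactants: 18 (1R,5S)-5-{[(tert-butyldimethylsilyl)oxy]methyl}-4,6,6-trimethylcyclohex-3-en-1-yl 3-methylbutanoate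
Product: 19 (1R,5S)-5-(hydroxymethyl)-4,6,6-trimethylcyclohex-3-en-1-yl 3-methylbutanoate
Conditions: HF·pyridine, pyridine, THF, 0 °C to rt
Reagents that add atoms: none
Why: Fluoride cleavage of the primary silyl ether under non-basic conditions, chosen so that the isovalerate neither migrates to the primary oxygen nor is cleaved.

Step 13
Reactants: 19 (1R,5S)-5-(hydroxymethyl)-4,6,6-trimethylcyclohex-3-en-1-yl 3-methylbutanoate; 20 umbelliferone (7-hydroxy-2H-chromen-2-one)
Product: 21 (1R,5S)-4,6,6-trimethyl-5-{[(2-oxo-2H-chromen-7-yl)oxy]methyl}cyclohex-3-en-1-yl 3-methylbutanoate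
Conditions: PPh3, DIAD, THF, 0 °C to rt
Reagents that add atoms: none
Why: Mitsunobu etherification: the acidic phenol (pKa about 8) protonates the betaine and its phenoxide displaces the alkoxyphosphonium group at the primary carbon. The carbon attacked is not a stereocentre, and the neutral conditions spare the isovalerate and the coumarin lactone.

## Compound list

1 | (R)-carvone | CC1=CC[C@H](CC1=O)C(C)=C | starting material
2 | (5R)-5-(2-bromopropan-2-yl)-2-methylcyclohex-2-en-1-one | CC1=CC[C@H](CC1=O)C(C)(C)Br | intermediate
3 | (1S,6R)-3,7,7-trimethylbicyclo[4.1.0]hept-3-en-2-one (car-3-en-2-one) | CC1=CC[C@@H]2[C@H](C1=O)C2(C)C | intermediate (not isolated)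
4 | 2,6,6-trimethylcyclohepta-2,4-dien-1-one (eucarvone) | CC1=CC=CC(C)(C)CC1=O | intermediate
5 | (4R,5S)-4,5-epoxy-2,6,6-trimethylcyclohept-2-en-1-one | CC1=C[C@H]2O[C@H]2C(C)(C)CC1=O | intermediate
6 | (5R)-5-hydroxy-2,6,6-trimethylcyclohept-2-en-1-one | CC1=CC[C@@H](O)C(C)(C)CC1=O | intermediate
7 | (5R)-5-[(tert-butyldimethylsilyl)oxy]-2,6,6-trimethylcyclohept-2-en-1-one | CC1=CC[C@@H](O[Si](C)(C)C(C)(C)C)C(C)(C)CC1=O | intermediate
8 | (5R)-5-[(tert-butyldimethylsilyl)oxy]-2,6,6-trimethyl-7-(trifluoroacetyl)cyclohept-2-en-1-one (C7 epimers and enol form) | CC1=CC[C@@H](O[Si](C)(C)C(C)(C)C)C(C)(C)C(C(=O)C(F)(F)F)C1=O | intermediate (not isolated)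
9 | (5R)-5-[(tert-butyldimethylsilyl)oxy]-7-diazo-2,6,6-trimethylcyclohept-2-en-1-one | CC1=CC[C@@H](O[Si](C)(C)C(C)(C)C)C(C)(C)C(=[N+]=[N-])C1=O | intermediate
10 | [(5R)-5-[(tert-butyldimethylsilyl)oxy]-2,6,6-trimethylcyclohex-2-en-1-ylidene]methanone (vinylketene) | CC1=CC[C@@H](O[Si](C)(C)C(C)(C)C)C(C)(C)C1=C=O | intermediate (not isolated)
11 | [(5R)-5-[(tert-butyldimethylsilyl)oxy]-2,6,6-trimethylcyclohex-2-en-1-ylidene](methoxy)methanol (ester dienol, either geometry) | CC1=CC[C@@H](O[Si](C)(C)C(C)(C)C)C(C)(C)C1=C(O)OC | intermediate (not isolated)
12 | methyl (1S,5R)-5-[(tert-butyldimethylsilyl)oxy]-2,6,6-trimethylcyclohex-2-ene-1-carboxylate | CC1=CC[C@@H](O[Si](C)(C)C(C)(C)C)C(C)(C)[C@H]1C(=O)OC | intermediate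
13 | methyl (1S,5R)-5-hydroxy-2,6,6-trimethylcyclohex-2-ene-1-carboxylate | CC1=CC[C@@H](O)C(C)(C)[C@H]1C(=O)OC | intermediate
14 | (1S,5R)-2,8,8-trimethyl-6-oxabicyclo[3.2.1]oct-2-en-7-one | CC1=CC[C@@H]2C(C)(C)[C@H]1C(=O)O2 | intermediate
15 | (1R,5S)-5-(hydroxymethyl)-4,6,6-trimethylcyclohex-3-en-1-ol | CC1=CC[C@@H](O)C(C)(C)[C@H]1CO | intermediate
16 | 3-methylbutanoyl chloride (isovaleryl chloride) | CC(C)CC(Cl)=O | starting material
17 | (1R,5S)-5-{[(tert-butyldimethylsilyl)oxy]methyl}-4,6,6-trimethylcyclohex-3-en-1-ol | CC1=CC[C@@H](O)C(C)(C)[C@H]1CO[Si](C)(C)C(C)(C)C | intermediate (not isolated)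
18 | (1R,5S)-5-{[(tert-butyldimethylsilyl)oxy]methyl}-4,6,6-trimethylcyclohex-3-en-1-yl 3-methylbutanoate | CC1=CC[C@@H](OC(=O)CC(C)C)C(C)(C)[C@H]1CO[Si](C)(C)C(C)(C)C | intermediate
19 | (1R,5S)-5-(hydroxymethyl)-4,6,6-trimethylcyclohex-3-en-1-yl 3-methylbutanoate | CC1=CC[C@@H](OC(=O)CC(C)C)C(C)(C)[C@H]1CO | intermediate
20 | umbelliferone (7-hydroxy-2H-chromen-2-one) | Oc1ccc2ccc(=O)oc2c1 | starting material
21 | (1R,5S)-4,6,6-trimethyl-5-{[(2-oxo-2H-chromen-7-yl)oxy]methyl}cyclohex-3-en-1-yl 3-methylbutanoate | CC1=CC[C@@H](OC(=O)CC(C)C)C(C)(C)[C@H]1COc1ccc2ccc(=O)oc2c1 | target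

## Step count and least certain steps

Total step count: 13. Longest linear sequence: 13 steps, from 1 to 21; compounds 16 and 20 enter as purchased materials.

**Step 7 (key step).** The excited diazo ketone may be diverted into O–H insertion with methanol or into methyl migration from the neighbouring quaternary carbon, and the vinylketene may be consumed photochemically before methanol traps it. Fallback, an ionic contraction that forms the same bond: set out from silyl enone 7, deprotonate with LiN(SiMe3)2 at −78 °C and brominate the enolate with NBS to give (5R)-7-bromo-5-[(tert-butyldimethylsilyl)oxy]-2,6,6-trimethylcyclohept-2-en-1-one F1 as a mixture of C7 epimers. Treat it with NaOMe in MeOH at 0 °C. Methoxide adds to the carbonyl, and because C2 carries no hydrogen a cyclopropanone cannot form, so the alkoxide collapses with shift of the alkenyl carbon onto C7 and loss of bromide (quasi-Favorskii contraction). C1 is then set by inversion at the brominated carbon, so ester 12 should be accompanied by its C1 epimer, methyl (1R,5R)-5-[(tert-butyldimethylsilyl)oxy]-2,6,6-trimethylcyclohex-2-ene-1-carboxylate F2. The unseparated pair is desilylated as in step 8, F2 giving methyl (1R,5R)-5-hydroxy-2,6,6-trimethylcyclohex-2-ene-1-carboxylate F3 beside 13. The epimerising base of step 9 carries F3 through the ester dienolate into 13 and on to lactone 14, where the fallback rejoins the route.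

**Step 3.** Enantioselectivity may be insufficient, or the oxidant may attack the enone alkene, because recognition of a dienone cis-alkene flanked by a quaternary carbon rests on analogy. Fallback by resolution: set out from 4 and epoxidise with mCPBA (NaHCO3, CH2Cl2) to racemic 4,5-epoxy-2,6,6-trimethylcyclohept-2-en-1-one F4. Open it as in step 4 to racemic 5-hydroxy-2,6,6-trimethylcyclohept-2-en-1-one F5. Esterify with (S)-2-methoxy-2-phenylacetic acid (DCC, DMAP) and separate the two diastereomeric esters by chromatography to obtain (1R)-2,2,5-trimethyl-4-oxocyclohept-5-en-1-yl (2S)-2-methoxy-2-phenylacetate F6. Methanolysis with K2CO3 in MeOH returns to 6, which enters step 5.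

**Step 4.** Hydride may be delivered to the wrong allyl terminus (the methyl-bearing carbon), giving the deconjugated ketone, or the epoxide may isomerise to a carbonyl compound at palladium. Fallback by single-electron reduction: set out from 5 and treat with SmI2 (THF–MeOH, −78 °C); cleavage of the C4–O bond from the ketyl and α-protonation of the dienolate give (5R)-5-hydroxy-2,6,6-trimethylcyclohept-3-en-1-one F7. DBU in CH2Cl2 moves the alkene into conjugation and returns to 6.

**Step 6.** Acylation of the enolate beside the quaternary carbon may be slow, letting γ-deprotonation and vinylogous elimination of silanolate toward the dienone compete. Fallback through an oxime (Forster reaction): set out from 7, form the kinetic enolate with LiN(SiMe3)2 and nitrosate it with isoamyl nitrite to give (5R)-5-[(tert-butyldimethylsilyl)oxy]-7-(hydroxyimino)-2,6,6-trimethylcyclohept-2-en-1-one F8. Chloramine (aqueous NH3, NaOCl) converts the oxime into the diazo group and returns to 9.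

**Step 9.** Equilibration at C1 may stop short, or the alkene may wander into conjugation or into the exocyclic position through the shared dienolate before lactonisation. Fallback, moving the equilibration to the aldehyde level where enolisation is far easier: set out from ester 12 and reduce with i-Bu2AlH (CH2Cl2, −78 °C) to (5R)-5-[(tert-butyldimethylsilyl)oxy]-2,6,6-trimethylcyclohex-2-ene-1-carbaldehyde F9. Desilylation with AcOH-buffered n-Bu4NF gives (5R)-5-hydroxy-2,6,6-trimethylcyclohex-2-ene-1-carbaldehyde F10. A catalytic amount of DBU should funnel the material into the bridged hemiacetal (1S,5R)-2,8,8-trimethyl-6-oxabicyclo[3.2.1]oct-2-en-7-ol F11, since only the cis aldehyde can close. NaBH4 in MeOH reduces the lactol and returns to diol 15, which enters step 11.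

**Step 13.** Displacement at the β-branched primary carbon next to the quaternary centre may be slow enough for the alkoxyphosphonium ion to be intercepted by the hydrazide or for the neighbouring ester to migrate. Fallback by stepwise activation and alkylation: set out from 19 and treat with MsCl and Et3N (CH2Cl2, 0 °C) to give (1R,5S)-5-{[(methylsulfonyl)oxy]methyl}-4,6,6-trimethylcyclohex-3-en-1-yl 3-methylbutanoate F12. Heating with 20 and Cs2CO3 in DMF at 60 °C returns to 21.

## Further compounds

F1 | step 7 | (5R)-7-bromo-5-[(tert-butyldimethylsilyl)oxy]-2,6,6-trimethylcyclohept-2-en-1-one (C7 epimers) | CC1=CC[C@@H](O[Si](C)(C)C(C)(C)C)C(C)(C)C(Br)C1=O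
F2 | step 7 | methyl (1R,5R)-5-[(tert-butyldimethylsilyl)oxy]-2,6,6-trimethylcyclohex-2-ene-1-carboxylate | CC1=CC[C@@H](O[Si](C)(C)C(C)(C)C)C(C)(C)[C@@H]1C(=O)OC
F3 | step 7 | methyl (1R,5R)-5-hydroxy-2,6,6-trimethylcyclohex-2-ene-1-carboxylate | CC1=CC[C@@H](O)C(C)(C)[C@@H]1C(=O)OC
F4 | step 3 | racemic cis-4,5-epoxy-2,6,6-trimethylcyclohept-2-en-1-one | CC1=C[C@H]2O[C@H]2C(C)(C)CC1=O.CC1=C[C@@H]2O[C@@H]2C(C)(C)CC1=O
F5 | step 3 | racemic 5-hydroxy-2,6,6-trimethylcyclohept-2-en-1-one | CC1=CC[C@@H](O)C(C)(C)CC1=O.CC1=CC[C@H](O)C(C)(C)CC1=O
F6 | step 3 | (1R)-2,2,5-trimethyl-4-oxocyclohept-5-en-1-yl (2S)-2-methoxy-2-phenylacetate | CO[C@H](C(=O)O[C@@H]1CC=C(C)C(=O)CC1(C)C)c1ccccc1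
F7 | step 4 | (5R)-5-hydroxy-2,6,6-trimethylcyclohept-3-en-1-one (C2 epimers) | CC1C=C[C@@H](O)C(C)(C)CC1=O
F8 | step 6 | (5R)-5-[(tert-butyldimethylsilyl)oxy]-7-(hydroxyimino)-2,6,6-trimethylcyclohept-2-en-1-one | CC1=CC[C@@H](O[Si](C)(C)C(C)(C)C)C(C)(C)C(=NO)C1=O
F9 | step 9 | (5R)-5-[(tert-butyldimethylsilyl)oxy]-2,6,6-trimethylcyclohex-2-ene-1-carbaldehyde (C1 epimers) | CC1=CC[C@@H](O[Si](C)(C)C(C)(C)C)C(C)(C)C1C=O
F10 | step 9 | (5R)-5-hydroxy-2,6,6-trimethylcyclohex-2-ene-1-carbaldehyde (C1 epimers) | CC1=CC[C@@H](O)C(C)(C)C1C=O
F11 | step 9 | (1S,5R)-2,8,8-trimethyl-6-oxabicyclo[3.2.1]oct-2-en-7-ol (anomers) | CC1=CC[C@@H]2C(C)(C)[C@H]1C(O)O2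
F12 | step 13 | (1R,5S)-5-{[(methylsulfonyl)oxy]methyl}-4,6,6-trimethylcyclohex-3-en-1-yl 3-methylbutanoate | CC1=CC[C@@H](OC(=O)CC(C)C)C(C)(C)[C@H]1COS(C)(=O)=O
A1 | alternative 1 | (4R)-4-(methoxymethoxy)-1,3,3-trimethylcyclohex-1-ene | CC1=CC(C)(C)[C@H](OCOC)CC1
A2 | alternative 1 | (1S,5R)-2,8,8-trimethyl-6-oxabicyclo[3.2.1]oct-2-ene | CC1=CC[C@@H]2C(C)(C)[C@H]1CO2
A3 | alternative 1 | (1R,5S)-5-(chloromethyl)-4,6,6-trimethylcyclohex-3-en-1-yl 3-methylbutanoate | CC1=CC[C@@H](OC(=O)CC(C)C)C(C)(C)[C@H]1CCl
A4 | alternative 2 | (3R)-2-ethenyl-2,4,4-trimethyl-3-{[tri(propan-2-yl)silyl]oxymethyl}cyclobutan-1-ol (configuration at C1 and C2 left open) | C=CC1(C)C(O)C(C)(C)[C@H]1CO[Si](C(C)C)(C(C)C)C(C)C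
A5 | alternative 2 | (1R,5S)-4,6,6-trimethyl-5-{[tri(propan-2-yl)silyl]oxymethyl}cyclohex-3-en-1-ol | CC1=CC[C@@H](O)C(C)(C)[C@H]1CO[Si](C(C)C)(C(C)C)C(C)C
A6 | alternative 3 | (1R,5R)-4,6,6-trimethylbicyclo[3.1.1]hept-3-en-2-one (verbenone) | CC1=CC(=O)[C@@H]2C[C@H]1C2(C)C
A7 | alternative 3 | (1S,5R)-2,7,7-trimethylbicyclo[3.1.1]hept-2-en-6-one (chrysanthenone) | CC1=CC[C@@H]2C(C)(C)[C@H]1C2=O
A8 | alternative 3 | (1S,5R)-2,8,8-trimethyl-6-oxabicyclo[3.2.1]oct-2-en-7-one (identical with 14) | CC1=CC[C@@H]2C(C)(C)[C@H]1C(=O)O2
A9 | alternative 3 | (1R,5S)-4,8,8-trimethyl-6-oxabicyclo[3.2.1]oct-3-en-7-one | CC1=CC[C@@H]2C(C)(C)[C@H]1OC2=O
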